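Your hunch, that this flask's yield can be read straight off the gamma run, is the trap: at the same 12.0 h, theta, with its larger charge, shows 10.2 % of its substrate as target, less than the 19.8 % in gamma.

| flask | substrate | gas | remark | time |
|---|---|---|---|---|
| gamma | 0.35 M | 200 mM (held) | run made earlier |  |
| theta | 1.4 M | 200 mM (held) | run made earlier |  |
| flask | 0.71 M | 200 mM (held) |  | 10 h |

| run | time / h | target / % |
|---|---|---|
| gamma | 1.00 | 0.9 |
| gamma | 3.00 | 4.6 |
| gamma | 6.00 | 10.2 |
| gamma | 8.00 | 11.9 |
| gamma | 12.0 | 19.8 |
| theta | 2.50 | 0.9 |
| theta | 5.00 | 4.3 |
| theta | 8.00 | 7.3 |
| theta | 10.0 | 9.1 |
| theta | 12.0 | 10.2 |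

(scatter of a reading: 1 percentage point)

1. how much target there is at 10 h, in percent of the substrate charged
2. concentration of coupling partner in solution at 10 h, in percent of saturation

So I compare amounts at that one moment, not percentages. As read, gamma holds 0.0693 M of target and theta 0.143 M, so 4.00 times the charge gives 2.06 times the target. I call g the charge exponent (an apparent reaction order): the power of the charge that the target made in a fixed time follows. These two readings put it at 0.522, with their scatter in it. Since g is less than 1, I take the percentage at a fixed time, with the gas held as in these runs, to follow the charge to the power g minus one, so that it falls as the charge rises.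

Scaled from gamma, I expect this flask to hold 14.1 % at 12.0 h, and the ratio of the last two theta readings brings my estimate to 12.6 % at 10 h. The exponent says nothing about the coupling partner, so for saturation I take the forecast's figure as it stands. The forecast gives 12.2 % and 57 %, judging that “gas transfer is starting to limit the reaction”; its yield sits a little below mine and comes by another route.

The flask gives 12.2 % of target, with the coupling partner at 63.9 % of saturation, higher than the forecast.

    substrate → side product A (k = 8.39 × 10⁻⁶ /s)
    2 substrate → side product B (k = 3.30 × 10⁻⁵ /M/s)
    gas ⇌ coupling partner, rate k3*(csat - [coupling partner]) (kL = 5.11 × 10⁻⁵ /s)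
    substrate + coupling partner → target (k = 9.83 × 10⁻⁵ /M/s)

At 10.0 h side product B, in which each unit counts as two substrate, holds 49.0 % of this flask's charge, against 28.0 % in the same flask charged with 0.28 M. Carrying g from this flask's result to that smaller charge gives 19.0 % of target, and that flask stands at 18.2 %.

The readings are calculated with constants of no real substance; noise was put on by code.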